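**Plan**
- Late-stage cuts: the acid comes from its methyl ester, the 9α-alcohol from a C9 ketone, and the 11α-alcohol from the 10,11-alkene of a cyclopentenone (via the epoxy ketone). C13=C14 is cut by Horner–Wadsworth–Emmons olefination, and C15 is set by ketone reduction.
- Ring cuts: C8–C12 and C9–C10. The cyclopentane carries its two chains trans on the adjacent ring carbons C8 and C12, and C9, the oxygenated neighbour of C8, can enter as a nitro-bearing carbon. The ring is therefore a formal (3+2) adduct of succinaldehyde (C10–C13) and a nitroalkene holding C1–C9.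
- Forward order: cyclooctene gives the C1–C8 aldehyde ester and nitromethane adds C9. The amine-catalysed Michael–Henry sequence closes the only ring, then the ω-chain is attached and the ring is adjusted (nitro aldol, nitroalkene, enone, epoxy ketone, ketol, diol).
- Stereochemistry: C8 from the (S)-diarylprolinol silyl ether catalyst; C12 by base equilibration to trans; C15 from (−)-Ipc2BCl; C11 from epoxidation anti to the C12 chain; C9 from hydride attack anti to the C8 chain.

Key step: step 5

Assumption: prostaglandin numbering (C1–C20) is used for all intermediates. The nitro aldol compounds 11, 12, 14 and 15 are carried as mixtures at C9 and C10, because both centres are flattened in steps 8 and 9.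

**Step 1**
Reactants: 1 2,5-dimethoxytetrahydrofuran
Product: 2 succinaldehyde (butanedial)
Conditions: H2O, 90 °C; then distillation, used fresh
Reagents that add atoms: water, O
Why: Hydrolysis of the cyclic bis-acetal in hot water releases the dialdehyde, which is distilled from methanol and water and used at once (acetal hydrolysis).

**Step 2**
Reactants: 3 cis-cyclooctene
Product: 5 methyl 8-oxooctanoate, via 8-hydroperoxy-8-methoxyoctanal 4 (not isolated)
Conditions: O3, CH2Cl2/MeOH, NaHCO3, −78 °C; then Ac2O, Et3N, CH2Cl2, 0 °C to rt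
Reagents that add atoms: ozone, [O-][O+]=O; methanol, CO
Why: Ozonolysis in methanol traps the carbonyl oxide as the methoxy hydroperoxide while the other terminus stays an aldehyde, and acetylation followed by base-induced fragmentation of the peracetate gives the methyl ester (ozonolysis of a cycloalkene to differentiated termini).

**Step 3**
Reactants: 5 methyl 8-oxooctanoate; 6 nitromethane
Product: 7 methyl 8-hydroxy-9-nitrononanoate (racemic)
Conditions: MeNO2 (5 equiv), 1,1,3,3-tetramethylguanidine (10 mol%), THF, 0 °C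
Reagents that add atoms: none
Why: Base-catalysed Henry (nitroaldol) addition of nitromethane to the unhindered aldehyde; the new carbinol centre is racemic and is removed in step 4.

**Step 4**
Reactants: 7 methyl 8-hydroxy-9-nitrononanoate
Product: 9 methyl (E)-9-nitronon-8-enoate, via nitro mesylate 8 (not isolated)
Conditions: MsCl, Et3N, CH2Cl2, 0 °C
Reagents that add atoms: none
Why: Mesylation of the β-nitro alcohol and triethylamine-induced β-elimination through the nitronate give the conjugated nitroalkene, the E isomer being strongly favoured thermodynamically (dehydration of a Henry adduct).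

**Step 5**
Reactants: 2 succinaldehyde; 9 methyl (E)-9-nitronon-8-enoate
Product: 12 methyl 7-[(1R,5S)-5-formyl-3-hydroxy-2-nitrocyclopentyl]heptanoate (chains trans), via open-chain Michael adduct 10 (not isolated), via cis-formyl cyclopentane 11 (not isolated)
Conditions: (S)-α,α-diphenylprolinol trimethylsilyl ether (10 mol%), 4-nitrophenol (10 mol%), 2 in excess, MeCN, rt; then i-Pr2NEt, 0 °C
Reagents that add atoms: none
Why: The secondary amine condenses with one formyl group of 2 to give an E-enamine whose C12 adds to C8 of nitroalkene 9 (C8–C12), and after hydrolysis of the iminium ion the added i-Pr2NEt generates the C9 nitronate, which attacks the remaining aldehyde at C10 (C9–C10); this is the diarylprolinol silyl ether catalysed Michael addition of aldehydes to nitroalkenes followed by an intramolecular Henry reaction. The cyclopentane closes in the 5-exo-trig mode, the alternative attack on the C13 formyl group being a strained 4-exo closure. C8 is set by the catalyst: the diphenyl(silyloxy)methyl group blocks one enamine face and the nitroalkene approaches the other in the acyclic synclinal arrangement, which with the (S)-catalyst should give the 8R configuration. C12 is formed cis to the C8 chain in the syn-selective Michael step, but it is α to the formyl group and should equilibrate under the amine base to the trans (12S) aldehyde. C9 and C10 arise in the reversible Henry step and need no control, since both are erased later. The step needs cross-reaction of a mono-enamine in preference to self-aldol of 2, which the high electrophilicity of the nitroalkene, the acid co-catalyst and the excess of 2 should secure.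

**Step 6**
Reactants: 12 methyl 7-[(1R,5S)-5-formyl-3-hydroxy-2-nitrocyclopentyl]heptanoate; 13 dimethyl (2-oxoheptyl)phosphonate
Product: 14 methyl 7-[(1R,5R)-3-hydroxy-2-nitro-5-[(1E)-3-oxooct-1-enyl]cyclopentyl]heptanoate
Conditions: LiCl, i-Pr2NEt, MeCN, 0 °C to rt
Reagents that add atoms: none
Why: Horner–Wadsworth–Emmons olefination under Masamune–Roush conditions, mild enough for the epimerisable nitro aldol aldehyde, with the stabilised phosphonate anion giving the E-enone.

**Step 7**
Reactants: 14 methyl 7-[(1R,5R)-3-hydroxy-2-nitro-5-[(1E)-3-oxooct-1-enyl]cyclopentyl]heptanoate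
Product: 15 methyl 7-[(1R,5R)-3-hydroxy-5-[(1E,3S)-3-hydroxyoct-1-enyl]-2-nitrocyclopentyl]heptanoate
Conditions: (−)-Ipc2BCl (3 equiv), THF, −40 to −20 °C; then aq. NaHCO3
Reagents that add atoms: none
Why: Asymmetric ketone reduction with B-chlorodiisopinocampheylborane, in which hydride passes from an isopinocampheyl group through a six-membered boat-like transition state with the alkenyl group as the large substituent, so the (−)-reagent should give the 15S allylic alcohol; nitro and ester groups are inert and the free C10 hydroxyl only consumes reagent.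

**Step 8**
Reactants: 15 methyl 7-[(1R,5R)-3-hydroxy-5-[(1E,3S)-3-hydroxyoct-1-enyl]-2-nitrocyclopentyl]heptanoate
Product: 16 methyl 7-[(1R,5R)-5-[(1E,3S)-3-hydroxyoct-1-enyl]-2-nitrocyclopent-2-en-1-yl]heptanoate
Conditions: acidic Al2O3, ClCH2CH2Cl, 60 °C
Reagents that add atoms: none
Why: Alumina-promoted dehydration of the β-nitro alcohol (β-elimination through the surface-bound nitronate) should give the C9=C10 nitroalkene from every C9/C10 diastereomer, while the C15 allylic alcohol, which has no acidifying neighbour, is left alone.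

**Step 9**
Reactants: 16 methyl 7-[(1R,5R)-5-[(1E,3S)-3-hydroxyoct-1-enyl]-2-nitrocyclopent-2-en-1-yl]heptanoate
Product: 17 methyl 7-[(1R,2S)-2-[(1E,3S)-3-hydroxyoct-1-enyl]-5-oxocyclopent-3-en-1-yl]heptanoate (the 10,11-unsaturated C9 ketone)
Conditions: DABCO (2 equiv), O2 (1 atm), MeCN, 0 °C to rt
Reagents that add atoms: dioxygen, O=O
Why: Base-mediated aerobic Nef reaction: DABCO removes the γ-proton at C11 to give the dienyl nitronate, which is oxygenated at C9 and loses nitrite, leaving the C9 ketone conjugated with the new C10=C11 alkene.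

**Step 10**
Reactants: 17 methyl 7-[(1R,2S)-2-[(1E,3S)-3-hydroxyoct-1-enyl]-5-oxocyclopent-3-en-1-yl]heptanoate
Product: 18 methyl 7-[(1S,2R,3R,5S)-2-[(1E,3S)-3-hydroxyoct-1-enyl]-4-oxo-6-oxabicyclo[3.1.0]hexan-3-yl]heptanoate (10α,11α-epoxy ketone)
Conditions: 30% aq. H2O2, NaOH (cat.), MeOH, −40 °C
Reagents that add atoms: hydrogen peroxide, OO
Why: Weitz–Scheffer nucleophilic epoxidation of the cyclopentenone, in which hydroperoxide adds to C11 anti to the adjacent C12 chain so that the 10α,11α-epoxide (11S oxygen) should predominate; the isolated C13=C14 alkene is not attacked.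

**Step 11**
Reactants: 18 methyl 7-[(1S,2R,3R,5S)-2-[(1E,3S)-3-hydroxyoct-1-enyl]-4-oxo-6-oxabicyclo[3.1.0]hexan-3-yl]heptanoate
Product: 19 methyl 7-[(1R,2R,3R)-3-hydroxy-2-[(1E,3S)-3-hydroxyoct-1-enyl]-5-oxocyclopentyl]heptanoate (11α-hydroxy C9 ketone)
Conditions: Zn dust, NH4Cl, MeOH/H2O, rt
Reagents that add atoms: none
Why: Dissolving-metal reduction of the α,β-epoxy ketone cleaves the C10–O bond next to the carbonyl group and leaves the C11–O bond, so the 11α configuration is kept and the near-neutral medium avoids dehydration of the β-hydroxy ketone.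

**Step 12**
Reactants: 19 methyl 7-[(1R,2R,3R)-3-hydroxy-2-[(1E,3S)-3-hydroxyoct-1-enyl]-5-oxocyclopentyl]heptanoate
Product: 20 methyl 7-[(1R,2R,3R,5S)-3,5-dihydroxy-2-[(1E,3S)-3-hydroxyoct-1-enyl]cyclopentyl]heptanoate (methyl ester of the target)
Conditions: LiBH(s-Bu)3 (3.5 equiv), THF, −78 °C; then H2O
Reagents that add atoms: none
Why: Bulky trialkylborohydride reduction of the cyclopentanone, with hydride delivered to C9 from the β face, anti to the α-oriented C8 chain, giving the 9α (9S) alcohol; the ester is untouched at −78 °C.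

**Step 13**
Reactants: 20 methyl 7-[(1R,2R,3R,5S)-3,5-dihydroxy-2-[(1E,3S)-3-hydroxyoct-1-enyl]cyclopentyl]heptanoate
Product: 21 7-[(1R,2R,3R,5S)-3,5-dihydroxy-2-[(1E,3S)-3-hydroxyoct-1-enyl]cyclopentyl]heptanoic acid (the target prostaglandin)
Conditions: LiOH, THF/H2O (3:1), 0 °C to rt; then 1 M HCl to pH 4, 0 °C
Reagents that add atoms: lithium hydroxide, [Li+].[OH-]
Why: Saponification of the methyl ester and careful acidification; the triol has no β-hydroxy ketone and is stable to hydroxide.

**Compound list**
1 | 2,5-dimethoxytetrahydrofuran (cis/trans mixture) | COC1CCC(OC)O1 | starting material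
2 | succinaldehyde | O=CCCC=O | intermediate
3 | cis-cyclooctene | C1CC/C=C\CCC1 | starting material
4 | 8-hydroperoxy-8-methoxyoctanal | O=CCCCCCCC(OC)OO | intermediate (not isolated)
5 | methyl 8-oxooctanoate | O=CCCCCCCC(=O)OC | intermediate
6 | nitromethane | C[N+](=O)[O-] | starting material
7 | methyl 8-hydroxy-9-nitrononanoate (racemic) | COC(=O)CCCCCCC(O)C[N+](=O)[O-] | intermediate
8 | methyl 8-(methanesulfonyloxy)-9-nitrononanoate (racemic) | COC(=O)CCCCCCC(OS(C)(=O)=O)C[N+](=O)[O-] | intermediate (not isolated)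
9 | methyl (E)-9-nitronon-8-enoate | COC(=O)CCCCCC/C=C/[N+](=O)[O-] | intermediate
10 | methyl (8R,9R)-9-formyl-8-(nitromethyl)-11-oxoundecanoate | O=C[C@H](CC=O)[C@@H](CCCCCCC(=O)OC)C[N+](=O)[O-] | intermediate (not isolated)
11 | methyl 7-[(1R,5R)-5-formyl-3-hydroxy-2-nitrocyclopentyl]heptanoate (chains cis; C9/C10 mixture) | O=C[C@H]1[C@@H](CCCCCCC(=O)OC)C([N+](=O)[O-])C(O)C1 | intermediate (not isolated)
12 | methyl 7-[(1R,5S)-5-formyl-3-hydroxy-2-nitrocyclopentyl]heptanoate (chains trans; C9/C10 mixture) | O=C[C@@H]1[C@@H](CCCCCCC(=O)OC)C([N+](=O)[O-])C(O)C1 | intermediate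
13 | dimethyl (2-oxoheptyl)phosphonate | CCCCCC(=O)CP(=O)(OC)OC | starting material
14 | methyl 7-[(1R,5R)-3-hydroxy-2-nitro-5-[(1E)-3-oxooct-1-enyl]cyclopentyl]heptanoate (C9/C10 mixture) | CCCCCC(=O)/C=C/[C@@H]1[C@@H](CCCCCCC(=O)OC)C([N+](=O)[O-])C(O)C1 | intermediate
15 | methyl 7-[(1R,5R)-3-hydroxy-5-[(1E,3S)-3-hydroxyoct-1-enyl]-2-nitrocyclopentyl]heptanoate (C9/C10 mixture) | CCCCC[C@H](O)/C=C/[C@@H]1[C@@H](CCCCCCC(=O)OC)C([N+](=O)[O-])C(O)C1 | intermediate
16 | methyl 7-[(1R,5R)-5-[(1E,3S)-3-hydroxyoct-1-enyl]-2-nitrocyclopent-2-en-1-yl]heptanoate | CCCCC[C@H](O)/C=C/[C@@H]1[C@@H](CCCCCCC(=O)OC)C([N+](=O)[O-])=CC1 | intermediate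
17 | methyl 7-[(1R,2S)-2-[(1E,3S)-3-hydroxyoct-1-enyl]-5-oxocyclopent-3-en-1-yl]heptanoate (10,11-unsaturated C9 ketone) | CCCCC[C@H](O)/C=C/[C@@H]1[C@@H](CCCCCCC(=O)OC)C(=O)C=C1 | intermediate
18 | methyl 7-[(1S,2R,3R,5S)-2-[(1E,3S)-3-hydroxyoct-1-enyl]-4-oxo-6-oxabicyclo[3.1.0]hexan-3-yl]heptanoate | CCCCC[C@H](O)/C=C/[C@@H]1[C@@H](CCCCCCC(=O)OC)C(=O)[C@H]2O[C@@H]12 | intermediate
19 | methyl 7-[(1R,2R,3R)-3-hydroxy-2-[(1E,3S)-3-hydroxyoct-1-enyl]-5-oxocyclopentyl]heptanoate (11α-hydroxy C9 ketone) | CCCCC[C@H](O)/C=C/[C@@H]1[C@@H](CCCCCCC(=O)OC)C(=O)C[C@H]1O | intermediate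
20 | methyl 7-[(1R,2R,3R,5S)-3,5-dihydroxy-2-[(1E,3S)-3-hydroxyoct-1-enyl]cyclopentyl]heptanoate (methyl ester of the target) | CCCCC[C@H](O)/C=C/[C@@H]1[C@@H](CCCCCCC(=O)OC)[C@@H](O)C[C@H]1O | intermediate
21 | 7-[(1R,2R,3R,5S)-3,5-dihydroxy-2-[(1E,3S)-3-hydroxyoct-1-enyl]cyclopentyl]heptanoic acid (the target prostaglandin) | CCCCC[C@H](O)/C=C/[C@@H]1[C@@H](CCCCCCC(=O)O)[C@@H](O)C[C@H]1O | target

**Step count**
Total steps: 13. Longest linear sequence: 12 steps (steps 2–13, from cyclooctene); step 1 is the convergent branch to succinaldehyde.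

**Steps most likely to fail**

Step 5. Self-condensation and oligomerisation of the dialdehyde under amine catalysis may outrun the Michael addition, and equilibration at C12 may stop short. The fallback sets out from 9 and makes the same C8–C12 bond with commercial pent-4-enal (C=CCCC=O) as the donor under the same (S)-catalyst, which should give methyl (8R,9R)-9-formyl-8-(nitromethyl)dodec-11-enoate F1. Ozonolysis of its terminal alkene (O3, CH2Cl2, −78 °C; then Me2S) unmasks the second formyl group and rejoins the route at 10, which is cyclised and equilibrated to 12 with i-Pr2NEt as in the second stage of step 5.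

Step 9. The aerobic oxidation may stall at the deconjugated allylic nitro isomer, or the base may shift the ring alkene toward the C8–C12 position once the enone has formed. The fallback sets out from 16 and separates the nitro-to-carbonyl change from the desaturation. Conjugate reduction of the nitroalkene with NaBH4 in THF/MeOH at 0 °C should give methyl 7-[(1R,5R)-5-[(1E,3S)-3-hydroxyoct-1-enyl]-2-nitrocyclopentyl]heptanoate F2. A reductive Nef reaction of its nitronate (NaOMe, MeOH; then TiCl3, NH4OAc, H2O) should then give methyl 7-[(1R,2R)-2-[(1E,3S)-3-hydroxyoct-1-enyl]-5-oxocyclopentyl]heptanoate F3. Kinetic enolisation toward the C10 methylene with silylation (LiN(i-Pr)2, 2.2 equiv, Me3SiCl, THF, −78 °C) should give methyl 7-[(1R,5R)-2-(trimethylsilyloxy)-5-[(1E,3S)-3-(trimethylsilyloxy)oct-1-enyl]cyclopent-2-en-1-yl]heptanoate F4. Saegusa–Ito oxidation of this silyl enol ether (Pd(OAc)2, MeCN, rt), followed by citric acid in MeOH to free the C15 hydroxyl, rejoins the route at 17.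

Step 10. Facial selectivity in the peroxide addition may be poor, giving the 10β,11β-epoxide and hence the 11-epimer, and hydroxide may isomerise the enone. The fallback sets out from 17 and installs the C11 oxygen through boron. Copper-catalysed conjugate borylation (CuCl, NaOt-Bu, Xantphos, B2pin2, MeOH, THF, rt) should add the boryl group to C11 anti to the C12 chain. This gives methyl 7-[(1R,2R,3R)-2-[(1E,3S)-3-hydroxyoct-1-enyl]-5-oxo-3-(4,4,5,5-tetramethyl-1,3,2-dioxaborolan-2-yl)cyclopentyl]heptanoate F5. Oxidation with retention (NaBO3·4H2O, THF/H2O, rt) rejoins the route at 19, bypassing 18 and step 11.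

**Further compounds**
F1 | step 5 | methyl (8R,9R)-9-formyl-8-(nitromethyl)dodec-11-enoate | O=C[C@H](CC=C)[C@@H](CCCCCCC(=O)OC)C[N+](=O)[O-]
F2 | step 9 | methyl 7-[(1R,5R)-5-[(1E,3S)-3-hydroxyoct-1-enyl]-2-nitrocyclopentyl]heptanoate (C9 epimers) | CCCCC[C@H](O)/C=C/[C@@H]1[C@@H](CCCCCCC(=O)OC)C([N+](=O)[O-])CC1
F3 | step 9 | methyl 7-[(1R,2R)-2-[(1E,3S)-3-hydroxyoct-1-enyl]-5-oxocyclopentyl]heptanoate | CCCCC[C@H](O)/C=C/[C@@H]1[C@@H](CCCCCCC(=O)OC)C(=O)CC1
F4 | step 9 | methyl 7-[(1R,5R)-2-(trimethylsilyloxy)-5-[(1E,3S)-3-(trimethylsilyloxy)oct-1-enyl]cyclopent-2-en-1-yl]heptanoate | CCCCC[C@H](O[Si](C)(C)C)/C=C/[C@@H]1[C@@H](CCCCCCC(=O)OC)C(O[Si](C)(C)C)=CC1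
F5 | step 10 | methyl 7-[(1R,2R,3R)-2-[(1E,3S)-3-hydroxyoct-1-enyl]-5-oxo-3-(4,4,5,5-tetramethyl-1,3,2-dioxaborolan-2-yl)cyclopentyl]heptanoate | CCCCC[C@H](O)/C=C/[C@@H]1[C@@H](CCCCCCC(=O)OC)C(=O)C[C@H]1B2OC(C)(C)C(C)(C)O2
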